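The vessel takes its second end groups as a feed over 50 s and then stands until 8.0 h, and the examiner asks what it holds at the end.

first end groups 0.011 M; second end groups 0.0115 M (fed, over 50 s); time 8.0 h; the fed solution adds 0.50 times the starting volume

    first end groups ⇌ dormant form (K1 = 1.43, k1 = 0.122 min⁻¹)
    first end groups + second end groups ⇌ links (K2 = 53 M⁻¹, k2 = 1150 M⁻¹ min⁻¹)

- charges are per starting volume, the dose included; the dosed solution carries all of it
- what has gone from first end groups into another species counts as reacted, even if it can come back
- run time (flask): 8.0 h

- conversion of first end groups at 8.0 h
- amount of links at 8.0 h, in percent of the first end groups charged

*Is the time long enough?* Taken by itself, the dormancy step is reversible and first-order, so it integrates in closed form: the distance of first end groups from their equilibrium falls exponentially with the sum of the forward and backward constants, a relaxation time of 4.82 min. The run lasts 99.6 such times, so I reckon on equilibrium.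

*But the linking step pulls on the same end groups. Does that spoil the time?* Its backward constant is 21.7 min⁻¹, faster than the dormancy step's forward constant, so links follow as a fast pre-equilibrium. That may stretch the relaxation time, but the margin is wide.

*And the dose?* It lasts less than one relaxation time, and an equilibrium keeps no memory of its path. So the feed counts through its volume: 0.00733 M of first and 0.00767 M of second end groups in the final volume.

*How many links, then?* Free and dormant first end groups stand in a constant ratio, so linking sees the apparent link constant (a conditional constant), the linking equilibrium constant divided by one plus the dormancy constant: 21.8 M⁻¹. With L the links and a and b the diluted charges, L/((a−L)(b−L)) equals it. The smaller root gives 9.38 × 10⁻⁴ M, which is 12.8% links and a conversion of 64.1%.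

The forecast says 64.1% and 12.8%, on this ground: “Both steps relax within minutes”. My reckoning lands on the same figures.

The flask gives 64.1% and 12.8%. First end groups in this flask already stood at 36.4% after 0.400 h, much earlier than the asked time. With 88% of its charge of second end groups left in this flask, 0.00673 M, the apparent link constant times that amount, over one plus the same product, gives 12.8% links.

In the neighbour flask with 0.046 M of second end groups, the same constant and root give 37.8% links. The computed value there is 37.8%.

Its constants are those of an exercise, and the outcome is calculated.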